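The route rests on the 1,4-relationship between the C6 chlorine and the C2′ heteroatom across the exocyclic C1=C1′ alkene of the six-membered ring (C1 alkylidene, C2 CHCl beside C3 gem-dimethyl, C4 CHBr, C6 CHCl). A palladium-catalysed 1,4-chloroacetoxylation of the C6=C1–C1′=C2′ diene forms the C6–Cl and C2′–O bonds, the Z alkene and the C6 stereocentre in one operation, directed by the resident C2 chlorine. The precursor is vinylcyclohexene 13, which already carries the C2 chlorine and C4 bromine; it comes from 4,4-dimethylcyclohexadienone by asymmetric conjugate borylation, vinylation, invertive bromodeboronation and a transposing allylic chlorination. Deacetylation and Appel bromination finish the route.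

Key step: step 8

Assumption: the absolute sense of the copper-catalysed borylation in step 1 is set by the ligand enantiomer; the antipode that gives the (R)-boronate 3 is the one to use.
Remark on numbering: compounds 3 to 12 are numbered as in their names (C1 carbonyl or carbinol carbon, C2 vinyl-bearing carbon, C4 gem-dimethyl carbon, C5 boron- or bromine-bearing carbon). From 14 on the target numbering of the overview applies. C3 of 11 becomes C6 of 13 and C2 of 14 to 16.

Step 1
Reactants: 1 4,4-dimethylcyclohexa-2,5-dien-1-one; 2 bis(pinacolato)diboron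
Product: 3 (R)-4,4-dimethyl-5-(4,4,5,5-tetramethyl-1,3,2-dioxaborolan-2-yl)cyclohex-2-en-1-one
Conditions: CuCl (5 mol %), NaOtBu (6 mol %), (R)-1-[(S)-2-(diphenylphosphino)ferrocenyl]ethyldicyclohexylphosphine (6 mol %), 1 (1.3 equiv), MeOH (2 equiv), THF, 0 °C to rt
Reagents that add atoms: none
Why: Copper-catalysed asymmetric conjugate borylation of an enone: the chiral bisphosphine copper boryl adds across one enantiotopic face of either (homotopic) enone arm of the symmetric dienone, which sets C5 as R, and keeping the diboron limiting leaves the second arm untouched.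

Step 2
Reactants: 3 (R)-4,4-dimethyl-5-(4,4,5,5-tetramethyl-1,3,2-dioxaborolan-2-yl)cyclohex-2-en-1-one
Product: 4 (R)-2-iodo-4,4-dimethyl-5-(4,4,5,5-tetramethyl-1,3,2-dioxaborolan-2-yl)cyclohex-2-en-1-one
Conditions: I2 (1.5 equiv), pyridine/CH2Cl2 1:1, rt, dark
Reagents that add atoms: iodine, [I][I]
Why: Pyridine-promoted α-iodination of an enone (conjugate addition of pyridine, iodination of the enolate and elimination), a standard reaction of 4,4-dimethylcyclohexenones that touches only the vinylic C2–H and leaves the alkyl boronate and its stereocentre alone.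

Step 3
Reactants: 4 (R)-2-iodo-4,4-dimethyl-5-(4,4,5,5-tetramethyl-1,3,2-dioxaborolan-2-yl)cyclohex-2-en-1-one; 5 tributyl(vinyl)stannane
Product: 6 (R)-2-ethenyl-4,4-dimethyl-5-(4,4,5,5-tetramethyl-1,3,2-dioxaborolan-2-yl)cyclohex-2-en-1-one
Conditions: 5 (1.2 equiv), Pd2(dba)3 (2.5 mol %), AsPh3 (10 mol %), CuI (10 mol %), DMF, rt; product carried on without storage
Reagents that add atoms: none
Why: Stille coupling of an α-iodoenone with a vinylstannane under base-free, copper-assisted conditions, to which the secondary alkyl pinacol boronate is inert.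

Step 4
Reactants: 6 (R)-2-ethenyl-4,4-dimethyl-5-(4,4,5,5-tetramethyl-1,3,2-dioxaborolan-2-yl)cyclohex-2-en-1-one
Product: 7 (1S,5R)-2-ethenyl-4,4-dimethyl-5-(4,4,5,5-tetramethyl-1,3,2-dioxaborolan-2-yl)cyclohex-2-en-1-ol
Conditions: NaBH4 (1.1 equiv), CeCl3·7H2O (1.1 equiv), MeOH, −78 to −40 °C
Reagents that add atoms: none
Why: Luche 1,2-reduction of the enone, in which hydride attacks the carbonyl face opposite the C5 substituent as in other 5-substituted cyclohexenones, so that the new C1 carbinol is S with the hydroxyl cis to boron.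

Step 5
Reactants: 7 (1S,5R)-2-ethenyl-4,4-dimethyl-5-(4,4,5,5-tetramethyl-1,3,2-dioxaborolan-2-yl)cyclohex-2-en-1-ol
Product: 8 triethyl{[(1S,5R)-2-ethenyl-4,4-dimethyl-5-(4,4,5,5-tetramethyl-1,3,2-dioxaborolan-2-yl)cyclohex-2-en-1-yl]oxy}silane
Conditions: Et3SiCl (1.2 equiv), imidazole (2 equiv), CH2Cl2, 0 °C to rt
Reagents that add atoms: chlorotriethylsilane, CC[Si](Cl)(CC)CC
Why: Routine silylation of a secondary allylic alcohol, needed because a free hydroxyl would consume the aryllithium and its alkoxide would chelate boron in step 6.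

Step 6
Reactants: 8 triethyl{[(1S,5R)-2-ethenyl-4,4-dimethyl-5-(4,4,5,5-tetramethyl-1,3,2-dioxaborolan-2-yl)cyclohex-2-en-1-yl]oxy}silane
Product: 11 (1S,5S)-5-bromo-2-ethenyl-4,4-dimethylcyclohex-2-en-1-ol, via lithium boronate complex 9 (not isolated), via bromo silyl ether 10 (not isolated)
Conditions: 3,5-(CF3)2C6H3Li (1.2 equiv, from the aryl bromide and n-BuLi), THF, −78 °C; NBS (1.3 equiv), THF, −78 to 0 °C; then 1 M aq HCl, 0 °C to rt
Reagents that add atoms: N-bromosuccinimide, O=C1CCC(=O)N1Br
Why: Stereospecific halodeboronation of a secondary alkyl pinacol boronate through its aryl boronate complex: the electron-poor aryllithium adds to boron to give 9, NBS then attacks the C5 carbon from the side opposite boron (electrophilic substitution with inversion), which makes C5 S and places bromine trans to the C1 oxygen, and dilute acid finally cleaves the triethylsilyl ether.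

Step 7
Reactants: 11 (1S,5S)-5-bromo-2-ethenyl-4,4-dimethylcyclohex-2-en-1-ol
Product: 13 (4S,6S)-4-bromo-6-chloro-1-ethenyl-5,5-dimethylcyclohex-1-ene, via allylic chlorosulfite 12 (not isolated)
Conditions: SOCl2 (1.2 equiv), Et2O (dilute), −20 °C to rt, no base
Reagents that add atoms: thionyl chloride, O=S(Cl)Cl
Why: Chlorination of a secondary allylic alcohol with allylic transposition by internal return from its chlorosulfite (the SNi′ pathway of SOCl2 in ether without base): the pseudoaxial chlorosulfite of 12 hands chlorine to C3 on the face from which oxygen departs, so the new stereocentre (C6 of 13, S) is cis to the former hydroxyl and trans to bromine, and the ring alkene moves to C1=C2.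

Step 8
Reactants: 13 (4S,6S)-4-bromo-6-chloro-1-ethenyl-5,5-dimethylcyclohex-1-ene
Product: 14 (Z)-2-[(2S,4S,6S)-4-bromo-2,6-dichloro-3,3-dimethylcyclohexylidene]ethyl acetate
Conditions: Pd(OAc)2 (5 mol %), p-benzoquinone (2 equiv), LiCl (2 equiv), LiOAc·2H2O (4 equiv), AcOH–pentane, rt
Reagents that add atoms: lithium chloride, [Li+].[Cl-]; lithium acetate, [Li+].CC([O-])=O
Why: Divalent palladium binds the s-trans diene of 13 on the ring face opposite the pseudoaxial C2 chlorine, acetate attacks the primary terminus C2′ from outside, and an η3-allylpalladium unit over C1′–C1–C6 results. Chloride then attacks C6 on the face opposite the metal, and the zerovalent palladium set free is reoxidised by benzoquinone, so no ring is closed. The closest precedent is the palladium diacetate–benzoquinone 1,4-chloroacetoxylation of cyclic and acyclic conjugated dienes, here applied to a 1-vinylcyclohexene. The new C6 stereocentre (S) is controlled by the C2 chlorine: metal anti to it and chloride anti to the metal give the cis-2,6-dichloride, with both chlorines axial and free of A1,3 strain against the exocyclic alkene. The step needs regiocontrol (acetate at C2′ and chloride at C6 for the 1,4-adduct, the usual outcome when the allyl terminus remote from the acetate is attacked), face control (from the C2 chlorine) and geometry control (the CH2OAc group sits syn in the allyl intermediate because the diene reacts s-trans, which gives the Z alkene with C2′ cis to C2). The secondary bromide and the allylic chloride should be spectators under these oxidising, acidic conditions.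

Step 9
Reactants: 14 (Z)-2-[(2S,4S,6S)-4-bromo-2,6-dichloro-3,3-dimethylcyclohexylidene]ethyl acetate
Product: 15 (Z)-2-[(2S,4S,6S)-4-bromo-2,6-dichloro-3,3-dimethylcyclohexylidene]ethan-1-ol
Conditions: i-Bu2AlH (2.2 equiv), CH2Cl2, −78 °C; aq potassium sodium tartrate work-up
Reagents that add atoms: none
Why: Reductive cleavage of the acetate ester by an aluminium hydride at low temperature, chosen over basic methanolysis so that the two allylic chlorides and the secondary bromide never meet an alkoxide; no stereocentre or alkene is touched.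

Step 10
Reactants: 15 (Z)-2-[(2S,4S,6S)-4-bromo-2,6-dichloro-3,3-dimethylcyclohexylidene]ethan-1-ol
Product: 16 (1Z,2S,4S,6S)-4-bromo-1-(2-bromoethylidene)-2,6-dichloro-3,3-dimethylcyclohexane
Conditions: CBr4 (1.3 equiv), PPh3 (1.4 equiv), CH2Cl2, 0 °C
Reagents that add atoms: carbon tetrabromide, BrC(Br)(Br)Br
Why: Appel bromination, an SN2 displacement at the unhindered primary allylic carbon through the alkoxyphosphonium salt, which leaves the alkene geometry and the three secondary halides as they are.

Compound list
1 | 4,4-dimethylcyclohexa-2,5-dien-1-one | CC1(C)C=CC(=O)C=C1 | starting material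
2 | bis(pinacolato)diboron | CC1(C)OB(OC1(C)C)B1OC(C)(C)C(C)(C)O1 | starting material
3 | (R)-4,4-dimethyl-5-(4,4,5,5-tetramethyl-1,3,2-dioxaborolan-2-yl)cyclohex-2-en-1-one | CC1(C)[C@H](B2OC(C)(C)C(C)(C)O2)CC(=O)C=C1 | intermediate
4 | (R)-2-iodo-4,4-dimethyl-5-(4,4,5,5-tetramethyl-1,3,2-dioxaborolan-2-yl)cyclohex-2-en-1-one | CC1(C)[C@H](B2OC(C)(C)C(C)(C)O2)CC(=O)C(I)=C1 | intermediate
5 | tributyl(vinyl)stannane | C=C[Sn](CCCC)(CCCC)CCCC | starting material
6 | (R)-2-ethenyl-4,4-dimethyl-5-(4,4,5,5-tetramethyl-1,3,2-dioxaborolan-2-yl)cyclohex-2-en-1-one | CC1(C)[C@H](B2OC(C)(C)C(C)(C)O2)CC(=O)C(C=C)=C1 | intermediate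
7 | (1S,5R)-2-ethenyl-4,4-dimethyl-5-(4,4,5,5-tetramethyl-1,3,2-dioxaborolan-2-yl)cyclohex-2-en-1-ol (hydroxyl cis to boron) | CC1(C)[C@H](B2OC(C)(C)C(C)(C)O2)C[C@H](O)C(C=C)=C1 | intermediate
8 | triethyl{[(1S,5R)-2-ethenyl-4,4-dimethyl-5-(4,4,5,5-tetramethyl-1,3,2-dioxaborolan-2-yl)cyclohex-2-en-1-yl]oxy}silane | CC1(C)[C@H](B2OC(C)(C)C(C)(C)O2)C[C@H](O[Si](CC)(CC)CC)C(C=C)=C1 | intermediate
9 | lithium boronate complex of 8 with 3,5-bis(trifluoromethyl)phenyl on boron (ring stereocentres unchanged) | [Li+].CC1(C)[C@H]([B-]2(OC(C)(C)C(C)(C)O2)c2cc(cc(c2)C(F)(F)F)C(F)(F)F)C[C@H](O[Si](CC)(CC)CC)C(C=C)=C1 | intermediate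
10 | {[(1S,5S)-5-bromo-2-ethenyl-4,4-dimethylcyclohex-2-en-1-yl]oxy}triethylsilane | CC1(C)[C@@H](Br)C[C@H](O[Si](CC)(CC)CC)C(C=C)=C1 | intermediate
11 | (1S,5S)-5-bromo-2-ethenyl-4,4-dimethylcyclohex-2-en-1-ol (hydroxyl trans to bromine) | CC1(C)[C@@H](Br)C[C@H](O)C(C=C)=C1 | intermediate
12 | (1S,5S)-5-bromo-2-ethenyl-4,4-dimethylcyclohex-2-en-1-yl chlorosulfite | CC1(C)[C@@H](Br)C[C@H](OS(Cl)=O)C(C=C)=C1 | intermediate
13 | (4S,6S)-4-bromo-6-chloro-1-ethenyl-5,5-dimethylcyclohex-1-ene (chlorine trans to bromine) | CC1(C)[C@@H](Br)CC=C(C=C)[C@@H]1Cl | intermediate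
14 | (Z)-2-[(2S,4S,6S)-4-bromo-2,6-dichloro-3,3-dimethylcyclohexylidene]ethyl acetate | CC1(C)[C@@H](Br)C[C@H](Cl)/C(=C/COC(C)=O)[C@@H]1Cl | intermediate
15 | (Z)-2-[(2S,4S,6S)-4-bromo-2,6-dichloro-3,3-dimethylcyclohexylidene]ethan-1-ol | CC1(C)[C@@H](Br)C[C@H](Cl)/C(=C/CO)[C@@H]1Cl | intermediate
16 | (1Z,2S,4S,6S)-4-bromo-1-(2-bromoethylidene)-2,6-dichloro-3,3-dimethylcyclohexane (CNP0156384.1) | CC1(C)[C@@H](Br)C[C@H](Cl)/C(=C/CBr)[C@@H]1Cl | target

Total step count: 10. Longest linear sequence: 10 steps (1 to 16).

Steps most likely to fail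

Step 8 (key step). Facial discrimination in the palladium–diene coordination may be incomplete, because the axial C3 methyl group partly shields the face opposite the C2 chlorine. Chloride may also attack C1′ instead of C6 (1,2-adduct), and syn–anti equilibration of the allyl intermediate may erode the alkene geometry. The fallback sets out from 13. The ring alkene is epoxidised with mCPBA (NaHCO3 buffer) on the face opposite the pseudoaxial chlorine to give (1R,2R,4S,6R)-4-bromo-2-chloro-1-ethenyl-3,3-dimethyl-7-oxabicyclo[4.1.0]heptane F1. This vinyl epoxide is opened in a 1,4-sense with acetic acid and Pd(PPh3)4 (zerovalent palladium, Tsuji–Trost reaction) to (Z)-2-[(2S,4S,6R)-4-bromo-2-chloro-6-hydroxy-3,3-dimethylcyclohexylidene]ethyl acetate F2. The C6 hydroxyl is then replaced by chloride with inversion (PPh3, CCl4), and the route is rejoined at 14.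

Step 7. The chlorosulfite ion pair may collapse at C1 instead of C3 (substitution without transposition), full ionisation may lose the syn delivery, and the HCl formed may add to the diene.

Step 6. Attack of NBS at the carbon next to the quaternary centre may be slowed, so that single-electron oxidation of the boronate complex and radical bromination erode the inversion, and NBS may react with the diene. The fallback sets out from 8. The C–B bond is oxidised with NaBO3·4H2O (retention) to (1R,5S)-4-ethenyl-2,2-dimethyl-5-[(triethylsilyl)oxy]cyclohex-3-en-1-ol F3. Tf2O and pyridine convert it into (1R,5S)-4-ethenyl-2,2-dimethyl-5-[(triethylsilyl)oxy]cyclohex-3-en-1-yl trifluoromethanesulfonate F4. Displacement with LiBr (SN2, inversion) reaches 10, and removal of the silyl group with dilute acid as in step 6 rejoins the route at 11.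

Further compounds
F1 | step 8 | (1R,2R,4S,6R)-4-bromo-2-chloro-1-ethenyl-3,3-dimethyl-7-oxabicyclo[4.1.0]heptane | CC1(C)[C@@H](Br)C[C@H]2O[C@@]2(C=C)[C@@H]1Cl
F2 | step 8 | (Z)-2-[(2S,4S,6R)-4-bromo-2-chloro-6-hydroxy-3,3-dimethylcyclohexylidene]ethyl acetate | CC1(C)[C@@H](Br)C[C@@H](O)/C(=C/COC(C)=O)[C@@H]1Cl
F3 | step 6 | (1R,5S)-4-ethenyl-2,2-dimethyl-5-[(triethylsilyl)oxy]cyclohex-3-en-1-ol | CC1(C)[C@H](O)C[C@H](O[Si](CC)(CC)CC)C(C=C)=C1
F4 | step 6 | (1R,5S)-4-ethenyl-2,2-dimethyl-5-[(triethylsilyl)oxy]cyclohex-3-en-1-yl trifluoromethanesulfonate | CC1(C)[C@H](OS(=O)(=O)C(F)(F)F)C[C@H](O[Si](CC)(CC)CC)C(C=C)=C1
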